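Slowness came first: I asked how long incoming ligand lasts in a flask of starting complex.

common to all: starting complex 0.26 M
- winter: incoming ligand 0.17 M; leaving ligand 0.13 M; run made earlier
- noon: incoming ligand 1 M; leaving ligand 0.13 M; run made earlier
- beta: incoming ligand 0.390 M; leaving ligand 0.130 M; time 25 min
- zeta: incoming ligand 0.130 M; leaving ligand 0.130 M; time 25 min
- theta: incoming ligand 0.650 M; leaving ligand 0.130 M; time 25 min

| run | time / min | complex with two exchanged / % | starting complex / % |
|---|---|---|---|
| winter | 4.00 | 7.9 | 64.3 |
| winter | 8.00 | 12.5 | 49.8 |
| winter | 12.0 | 14.2 | 41.5 |
| winter | 20.0 | 15.9 | 33.6 |
| noon | 2.00 | 39.2 | 31.0 |
| noon | 6.00 | 50.6 | 6.7 |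
| noon | 12.0 | 55.2 | 0.8 |
| noon | 20.0 | 56.0 | 0 |

(readings scatter by 0.3 percentage points)

- a species is counted by the starting complex in it: one side product counts as two
- on the list of suspects stand: starting complex + incoming ligand -> leaving ligand + complex with one exchanged; complex with one exchanged + incoming ligand -> leaving ligand + complex with two exchanged; complex with two exchanged + incoming ligand <-> leaving ligand + complex with three exchanged; starting complex + complex with one exchanged -> side product

- which of these holds the largest part of the starting complex at the end of beta (starting complex / complex with one exchanged / complex with two exchanged / complex with three exchanged)
- which of these holds the largest part of the starting complex at the end of zeta (starting complex / complex with one exchanged / complex with two exchanged / complex with three exchanged)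
- which of these holds the largest part of the starting complex at the end of theta (starting complex / complex with one exchanged / complex with two exchanged / complex with three exchanged)
- final complex with two exchanged in zeta, as a percentage of the starting complex charged

In the noon run, with ligand near its charge, the first 2.00 min left 31.0 % of the starting complex. I read that as a first-exchange constant of 0.586 M⁻¹ min⁻¹; the forecast took about 0.55. While starting complex stands in excess, ligand decays pseudo-first-order. So I used the ligand half-life: ln(2) over that constant times the starting complex charged, 4.55 min. With the starting complex fixed, it doesn't depend on how much ligand went in.

Winter and zeta charge the same starting complex, so they share this half-life. Winter's last reading came after 4.39 half-lives, and zeta's 25 min holds 5.49. Falling starting complex stretches the half-life and the second exchange shortens it, so the count is rough. Still, the time is long against the half-life, so I expected zeta to end on its ligand budget, not on the clock. Ligand is the limiting reagent there, at 0.500 per starting complex.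

Winter had 0.654 per starting complex and reached 15.9 % of complex with two exchanged, which is 0.243 per unit of ligand. At that share zeta would give 12.2 %. I expected less, since zeta has less ligand per starting complex and side product competes for complex with one exchanged.

The forecast said complex with two exchanged for beta, starting complex for zeta, complex with two exchanged for theta, and 10.5 % for the final complex with two exchanged in zeta, below my figure. Its ground for zeta: “Zeta has only 50% ligand, which runs out.”

Zeta gave 10.4 %, and all three choices stood: complex with two exchanged, starting complex, complex with two exchanged.

    starting complex + incoming ligand → leaving ligand + complex with one exchanged (k = 0.0110 M⁻¹ s⁻¹)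
    complex with one exchanged + incoming ligand → leaving ligand + complex with two exchanged (k = 0.0480 M⁻¹ s⁻¹)
    complex with two exchanged + incoming ligand ⇌ leaving ligand + complex with three exchanged (K = 0.800, k = 0.00620 M⁻¹ s⁻¹)
    starting complex + complex with one exchanged → side product (k = 0.0290 M⁻¹ s⁻¹)

Left ten times as long, zeta stood at 11.0 %. Its ligand at 25.0 min was 5.1 % of the charge, or 4.29 halvings against my 5.49. With all else held, the answer for zeta moves 5 points at 0.341 or 0.638 ligand per starting complex, and as far at a starting complex charge of 0.199 M or 0.385 M. With the side-product step struck out it stands at 17.2 %. A neighbour of zeta, with 0.200 ligand per starting complex, has the same half-life, so my count gives 2.23 % of its ligand left. It kept 2.8 %, with 2.06 % of complex with two exchanged.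

Readings and results are simulated from invented constants.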